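**Retrosynthetic overview**
- Target 14 comes from its 7-O-benzyl ether 13 by hydrogenolysis, and 13 from isoflavanone 12 by dehydrogenation across C2–C3.
- Ring C is the only ring made (rings A and B are purchased arenes): O1–C2 forms by 6-endo oxa-Michael addition of the unmasked phenol of enone 10.
- Enone 10 is cut at C4a–C4 and C4–C3 into aryl iodide 5, carbon monoxide 9 and α-arylvinyl boronate 8 (three-component carbonylative Suzuki coupling).
- Feature used: the C4 carbonyl is a single carbon flanked by C4a of ring A and by C3, which carries ring B; C2 is a one-carbon unit bonded only to C3 and O1, so it can arrive as the terminal CH2 of the vinyl boronate.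
- 5 comes from O-benzylisovanillin 1 (Baeyer–Villiger, ortho-iodination, MOM ether); 8 from alkyne 6 and B2pin2 7 (Markovnikov protoboration).

Key step: step 5

Remark: 3-(benzyloxy)-4-methoxybenzaldehyde 1 (the O-benzyl ether of isovanillin) is taken as a purchased material. The target is achiral; the one stereocentre that appears on the way (C3 of 12) is formed racemic and is erased in step 7.

Step 1
Reactants: 1 3-(benzyloxy)-4-methoxybenzaldehyde
Product: 3 3-(benzyloxy)-4-methoxyphenol, via aryl formate 2 (not isolated)
Conditions: mCPBA (1.3 equiv), CH2Cl2, 0 °C to rt; aq. NaHCO3 wash; then K2CO3 (cat.), MeOH, rt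
Reagents that add atoms: mCPBA, OOC(=O)c1cccc(Cl)c1
Why: Baeyer–Villiger (Dakin-type) oxidation, in which the electron-rich aryl group carrying a para methoxy group migrates to oxygen and the resulting formate is methanolysed, while the benzyl and methyl ethers are inert.

Step 2
Reactants: 3 3-(benzyloxy)-4-methoxyphenol
Product: 4 5-(benzyloxy)-2-iodo-4-methoxyphenol
Conditions: NIS (1.05 equiv), TsOH·H2O (10 mol%), MeCN, 0 °C, dark
Reagents that add atoms: N-iodosuccinimide, O=C1CCC(=O)N1I
Why: Electrophilic aromatic iodination should go to the carbon that is ortho to the hydroxyl and para to the benzyloxy group, because it is doubly activated and open, whereas the other ortho carbon lies between two oxygen substituents.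

Step 3
Reactants: 4 5-(benzyloxy)-2-iodo-4-methoxyphenol
Product: 5 1-(benzyloxy)-4-iodo-2-methoxy-5-(methoxymethoxy)benzene
Conditions: NaH (1.2 equiv), THF/DMF, 0 °C; then MOMCl (1.2 equiv), 0 °C to rt
Reagents that add atoms: chloromethyl methyl ether (MOMCl), COCCl
Why: Williamson-type O-alkylation of the sodium phenoxide with the reactive α-chloro ether masks the ortho oxygen as an acetal that is stable to the basic coupling conditions and leaves the aryl iodide untouched.

Step 4
Reactants: 6 5-ethynyl-1,2,3-trimethoxybenzene; 7 bis(pinacolato)diboron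
Product: 8 4,4,5,5-tetramethyl-2-[1-(3,4,5-trimethoxyphenyl)ethenyl]-1,3,2-dioxaborolane
Conditions: (SIMes)CuCl (5 mol%; SIMes = 1,3-dimesitylimidazolidin-2-ylidene), NaOt-Bu (10 mol%), MeOH (2 equiv), THF, −50 to −15 °C
Reagents that add atoms: none
Why: Copper-catalysed protoboration (formal Markovnikov hydroboration) of a terminal aryl alkyne, in which the boryl complex of monovalent copper bearing an N-aryl carbene adds syn with boron at the aryl-bearing carbon and methanol protonates the terminal C–Cu bond.

Step 5
Reactants: 5 1-(benzyloxy)-4-iodo-2-methoxy-5-(methoxymethoxy)benzene; 8 4,4,5,5-tetramethyl-2-[1-(3,4,5-trimethoxyphenyl)ethenyl]-1,3,2-dioxaborolane; 9 carbon monoxide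
Product: 10 1-[4-(benzyloxy)-5-methoxy-2-(methoxymethoxy)phenyl]-2-(3,4,5-trimethoxyphenyl)prop-2-en-1-one
Conditions: Pd(PPh3)4 (5 mol%), K2CO3 (3 equiv), H2O (5 equiv), CO (balloon), anisole, 80 °C
Reagents that add atoms: none
Why: Zerovalent palladium should insert into the C–I bond of 5, CO should then insert to give an aroyl complex of divalent palladium (new C4a–C4 bond), base-assisted transfer of the α-arylvinyl group from boron and reductive elimination should form C4–C3 and release enone 10. The closest known reaction type is the carbonylative Suzuki–Miyaura coupling of aryl iodides with alkenylboron reagents. No ring is closed and no stereocentre is formed in this step. The selectivity needed is carbonylative over direct coupling (which would give a 1,1-diarylethene); it is secured by the electron-rich ortho-alkoxyaryl group, which migrates quickly onto CO, by the CO atmosphere, and by the slow transmetalation of the hindered 1,1-disubstituted boronate, which leaves time for insertion. The MOM ether keeps the ortho oxygen from intercepting the aroyl-palladium species, and the mild carbonate base should leave the α-methylene ketone intact.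

Step 6
Reactants: 10 1-[4-(benzyloxy)-5-methoxy-2-(methoxymethoxy)phenyl]-2-(3,4,5-trimethoxyphenyl)prop-2-en-1-one
Product: 12 rac-7-(benzyloxy)-6-methoxy-3-(3,4,5-trimethoxyphenyl)-2,3-dihydro-4H-chromen-4-one, via free phenol enone 11 (not isolated)
Conditions: TsOH·H2O (0.2 equiv), MeOH/THF, 45 °C; concentrate; then K2CO3 (0.5 equiv), MeCN, rt
Reagents that add atoms: none
Why: Acid-catalysed acetal exchange to methanol unmasks the ortho phenol (benzyl and methyl ethers are inert), and its phenoxide then adds to the terminal methylene of the enone in a 6-endo-trig oxa-Michael addition that closes ring C at O1–C2; C3 is protonated without control, so 12 is racemic, which does not matter because C3 becomes sp2 in step 7.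

Step 7
Reactants: 12 rac-7-(benzyloxy)-6-methoxy-3-(3,4,5-trimethoxyphenyl)-2,3-dihydro-4H-chromen-4-one
Product: 13 7-(benzyloxy)-6-methoxy-3-(3,4,5-trimethoxyphenyl)-4H-chromen-4-one
Conditions: DDQ (1.5 equiv), 1,4-dioxane, reflux
Reagents that add atoms: none
Why: DDQ dehydrogenation of a chroman-4-one, in which hydride loss from C2 (next to O1) of the enol form followed by proton loss gives the conjugated 4-pyranone ring and removes the C3 stereocentre, while a plain benzyl ether (unlike a p-methoxybenzyl ether) should tolerate the quinone.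

Step 8
Reactants: 13 7-(benzyloxy)-6-methoxy-3-(3,4,5-trimethoxyphenyl)-4H-chromen-4-one
Product: 14 7-hydroxy-6-methoxy-3-(3,4,5-trimethoxyphenyl)-4H-chromen-4-one
Conditions: H2 (1 atm), Pd/C (10 wt% Pd on carbon), EtOAc/MeOH, rt, stopped after one equivalent of H2
Reagents that add atoms: none
Why: Catalytic hydrogenolysis of the aryl benzyl ether should free the C7 phenol, since the C2=C3 bond of the chromone is a vinylogous ester that is reduced much more slowly and the four methyl ethers are inert.

**Compound list**
1 | 3-(benzyloxy)-4-methoxybenzaldehyde | COc1ccc(C=O)cc1OCc1ccccc1 | starting material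
2 | 3-(benzyloxy)-4-methoxyphenyl formate | COc1ccc(OC=O)cc1OCc1ccccc1 | intermediate (not isolated)
3 | 3-(benzyloxy)-4-methoxyphenol | COc1ccc(O)cc1OCc1ccccc1 | intermediate
4 | 5-(benzyloxy)-2-iodo-4-methoxyphenol | COc1cc(I)c(O)cc1OCc1ccccc1 | intermediate
5 | 1-(benzyloxy)-4-iodo-2-methoxy-5-(methoxymethoxy)benzene | COCOc1cc(OCc2ccccc2)c(OC)cc1I | intermediate
6 | 5-ethynyl-1,2,3-trimethoxybenzene | C#Cc1cc(OC)c(OC)c(OC)c1 | starting material
7 | bis(pinacolato)diboron | CC1(C)OB(OC1(C)C)B1OC(C)(C)C(C)(C)O1 | starting material
8 | 4,4,5,5-tetramethyl-2-[1-(3,4,5-trimethoxyphenyl)ethenyl]-1,3,2-dioxaborolane | C=C(B1OC(C)(C)C(C)(C)O1)c1cc(OC)c(OC)c(OC)c1 | intermediate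
9 | carbon monoxide | [C-]#[O+] | starting material
10 | 1-[4-(benzyloxy)-5-methoxy-2-(methoxymethoxy)phenyl]-2-(3,4,5-trimethoxyphenyl)prop-2-en-1-one | C=C(C(=O)c1cc(OC)c(OCc2ccccc2)cc1OCOC)c1cc(OC)c(OC)c(OC)c1 | intermediate
11 | 1-[4-(benzyloxy)-2-hydroxy-5-methoxyphenyl]-2-(3,4,5-trimethoxyphenyl)prop-2-en-1-one | C=C(C(=O)c1cc(OC)c(OCc2ccccc2)cc1O)c1cc(OC)c(OC)c(OC)c1 | intermediate (not isolated)
12 | rac-7-(benzyloxy)-6-methoxy-3-(3,4,5-trimethoxyphenyl)-2,3-dihydro-4H-chromen-4-one (racemic at C3) | COc1cc2C(=O)C(c3cc(OC)c(OC)c(OC)c3)COc2cc1OCc1ccccc1 | intermediate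
13 | 7-(benzyloxy)-6-methoxy-3-(3,4,5-trimethoxyphenyl)-4H-chromen-4-one | COc1cc2c(=O)c(-c3cc(OC)c(OC)c(OC)c3)coc2cc1OCc1ccccc1 | intermediate
14 | 7-hydroxy-6-methoxy-3-(3,4,5-trimethoxyphenyl)-4H-chromen-4-one | COc1cc2c(=O)c(-c3cc(OC)c(OC)c(OC)c3)coc2cc1O | target

**Step count**
Total steps: 8. Longest linear sequence: 7 steps (1, 2, 3, 5, 6, 7, 8); the boronate branch is one step (4) before the convergence.

**Steps most likely to fail**

Step 5 (key step). Direct coupling without CO uptake may compete, the hindered pinacol boronate may transmetalate so slowly that the aroyl-palladium species is hydrolysed to the acid, or the α-methylene ketone may oligomerise under base. The fallback builds the same ketone without CO and sets out from iodide 5. Iodine–magnesium exchange (i-PrMgCl·LiCl, THF, 0 °C) should give [4-(benzyloxy)-5-methoxy-2-(methoxymethoxy)phenyl]magnesium chloride F2. This is acylated with N-methoxy-N-methyl-2-(3,4,5-trimethoxyphenyl)acetamide F1 (made from commercial 3,4,5-trimethoxyphenylacetic acid with carbonyldiimidazole and N,O-dimethylhydroxylamine hydrochloride) to give the deoxybenzoin 1-[4-(benzyloxy)-5-methoxy-2-(methoxymethoxy)phenyl]-2-(3,4,5-trimethoxyphenyl)ethan-1-one F3. α-Methylenation of F3 with paraformaldehyde and diisopropylammonium trifluoroacetate in refluxing THF (Mannich-type condensation and elimination of water) comes back to the route at enone 10.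

Step 4. The regioselectivity of the Cu–B addition may erode with this fairly electron-rich aryl alkyne, so that boron is delivered in part to the terminal carbon and a hard-to-separate β-styryl boronate forms. The fallback sets out from alkyne 6. Markovnikov hydroiodination (NaI, TMSCl, H2O, MeCN, rt) should give 5-(1-iodoethenyl)-1,2,3-trimethoxybenzene F4. Miyaura borylation of F4 with bis(pinacolato)diboron 7 (PdCl2(PPh3)2, PPh3, KOPh, toluene, 50 °C) fixes boron at the internal carbon by construction and comes back at boronate 8.

Step 7. Dehydrogenation may stall, or DDQ may attack the electron-rich rings or the benzylic CH2 of the protecting group. The fallback sets out from isoflavanone 12. Soft enolisation (TMSOTf, Et3N, CH2Cl2, 0 °C) should give the silyl enol ether {[7-(benzyloxy)-6-methoxy-3-(3,4,5-trimethoxyphenyl)-2H-chromen-4-yl]oxy}(trimethyl)silane F5. Saegusa–Ito oxidation of F5 with Pd(OAc)2 in MeCN at rt (oxa-allyl complex of divalent palladium, β-hydride elimination from C2) comes back at isoflavone 13.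

**Further compounds**
F1 | step 5 | N-methoxy-N-methyl-2-(3,4,5-trimethoxyphenyl)acetamide | CON(C)C(=O)Cc1cc(OC)c(OC)c(OC)c1
F2 | step 5 | [4-(benzyloxy)-5-methoxy-2-(methoxymethoxy)phenyl]magnesium chloride | COCOc1cc(OCc2ccccc2)c(OC)cc1[Mg]Cl
F3 | step 5 | 1-[4-(benzyloxy)-5-methoxy-2-(methoxymethoxy)phenyl]-2-(3,4,5-trimethoxyphenyl)ethan-1-one | COCOc1cc(OCc2ccccc2)c(OC)cc1C(=O)Cc1cc(OC)c(OC)c(OC)c1
F4 | step 4 | 5-(1-iodoethenyl)-1,2,3-trimethoxybenzene | C=C(I)c1cc(OC)c(OC)c(OC)c1
F5 | step 7 | {[7-(benzyloxy)-6-methoxy-3-(3,4,5-trimethoxyphenyl)-2H-chromen-4-yl]oxy}(trimethyl)silane | COc1cc2C(O[Si](C)(C)C)=C(c3cc(OC)c(OC)c(OC)c3)COc2cc1OCc1ccccc1
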